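## The problem

The target is an isoflavanquinone. A 6,7-dimethoxychroman (aromatic ring A fused to pyran ring C) carries a 2,3-dimethoxy-1,4-benzoquinone (ring B) on C3 through the C3–C1' single bond. The only stereocenter is C3, which has the S configuration in the structure as drawn. It stands alone, so nothing in the molecule can relay its configuration and it must come from an external source of chirality. In the target, C3 is the γ-position of a quinone enone (C3–C1'=C6'–C5'=O), so acid or base can shift its hydrogen and racemise it; the quinone therefore has to be unveiled last and near neutrality. The quinone itself will not survive nucleophiles, reducing agents or hydrogenation. Ring A (O1, 6-OMe, 7-OMe, with O1 para to the C6 oxygen) is a hydroquinone diether that one-electron oxidants such as (NH4)2Ce(NO3)6 would attack, so ring B cannot be unmasked by oxidative demethylation. It has to come from a C2' phenol with a free C5' position and a phenol-selective oxidant. The feature that opens the key step is the oxygen pattern of ring A: O1 sits on C8a, para to the C6 oxygen and meta to the C7 oxygen. This is where a nucleophile ends up after adding to the ortho-quinone of a 4-alkylcatechol, so ring C can be closed through O1–C8a by oxidising a 6,7-catechol that carries the hydroxypropyl arm with C3 already in place.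

## Retrosynthesis

The last bond to be made is C5'=O. Target 21 is traced to phenol 20, whose ring B is a dimethoxyphenol with an unsubstituted para position. (KSO3)2NO oxidises such phenols to para-quinones and leaves aryl ethers alone. The neighbouring cut, oxidative demethylation of a ring-B hydroquinone diether, is rejected because ring A is itself a para-dialkoxybenzene. The forward reaction must be phenol-selective and mild enough for the C3 hydrogen.

Phenol 20 comes from MOM ether 19, and 19 from catechol 18 by methylation of the two ring-A hydroxyls. No skeletal bond is cut. The point is that the three ring-B oxygens are differentiated (two methyl, one acetal) from the start, while the two ring-A oxygens stay free until ring C is closed.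

Cutting O1–C8a of 18 opens ring C and leads to catechol 15, an acyclic 2,3-diarylpropan-1-ol. The usual isoflavan closure forms O1–C2 from a phenol and needs a third, differentiated oxygen on the benzyl arm. This cut needs only a symmetrical-looking catechol and uses the ring-A oxygen pattern itself to direct the closure. The precursor is simpler by one ring. The forward step passes through ortho-quinone 16 and quinone 17. It must choose C8a over C5, oxygen over carbon nucleophiles, and must leave C3 alone.

Catechol 15 is released from bis-benzyl ether 14 by hydrogenolysis, which is orthogonal to the MOM acetal and the methyl ethers.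

In 14 the C3–C4 bond next to the stereocenter is cut. This leads back through imide 13 and enolate 12 to arylacetyl imide 9 and benzylic bromide 11; auxiliary 7 fixes C3 in an Evans alkylation and is removed by hydride on the way to 14. Catalytic asymmetric hydroboration of a 1,1-disubstituted alkene would be shorter, but an ortho-alkoxy aryl group and a benzylic arm lie outside the secure range of that method. Alkylation of arylacetyl oxazolidinones with benzylic bromides is standard in isoflavan work, has a predictable sense, and gives diastereomers that can be purified. The forward reaction must not epimerise the acidic α-aryl position.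

Imide 9 is the acylation product of auxiliary 7 with arylacetic acid 6 (through anhydride 8). Acid 6 is cut at the C1'–CH2 bond. The MOM ether 2 of phenol 1 is lithiated next to the acetal (aryllithium 3) and alkylated with ethylene oxide to give alcohol 4, which is oxidised through aldehyde 5. The MOM group serves twice: as the director that fixes the 1',2',3',4' substitution pattern and as the mask of the later quinone oxygen. Electrophilic substitution of 1 would go para to the hydroxyl and give the wrong isomer.

Bromide 11 is made in one step from commercial alcohol 10. Compounds 1, 7 and 10 are the purchased starting materials.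

## Roads not taken

Alternative 1: The cut removes C3–C1' and passes through a pterocarpan with an extra C4–O bond.
- Forward step: 6,7-dimethoxy-2H-chromene A1 and 2,3-dimethoxy-1,4-benzoquinone A2 would be joined by the chiral Lewis acid TiCl2(TADDOLate) in a formal [3+2] cycloaddition. C3 of A1 attacks the unsubstituted C5 of the titanium-bound quinone, and the benzylic cation at C4 is caught by the neighbouring quinone oxygen. The product is the cis-fused pterocarpan A3. Hydrogenolysis of its benzylic C–O bond would give hydroquinone A4, and a mild oxidant the target.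
- Merits: the C3–C1' bond and the stereocenter are made in one convergent step. A2 is symmetrical, so no regiochemical question arises on the quinone. No protecting group is needed. The route would be about five steps, less than half of the chosen one.
- Weak points: the enantioselective version needs at least a full equivalent of the chiral titanium complex, and its selectivity depends strongly on both partners. A2 has a donor methoxy group beside each carbonyl and is a weaker acceptor than the mono-alkoxy quinones on which the method performs best. Competing [2+2] adducts and acid-induced oligomerisation of the electron-rich styrene A1 are expected. A3 forms as enantiomers, so a shortfall in selectivity cannot be corrected by simple separation.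
- Comparison: in step count and convergence this road is clearly better. The chosen plan sets against it an absolute configuration from a recoverable auxiliary with a predictable sense, a diastereomeric intermediate (13) that can be purified, and steps that are each well charted.

Alternative 2: The cut is C3–C4 together with O1–C2.
- Forward step: the enamine from [2-(benzyloxy)-3,4-dimethoxyphenyl]acetaldehyde A5 and a diarylprolinol silyl ether catalyst would add to the ortho-quinone methide 4,5-dimethoxy-6-methylidenecyclohexa-2,4-dien-1-one A7, set free by base from the sulfone 4,5-dimethoxy-2-[(4-methylbenzenesulfonyl)methyl]phenol A6. The phenoxide then closes onto the aldehyde carbon to give lactol A8 as an anomeric mixture. Reductive removal of the anomeric hydroxyl and debenzylation would converge on phenol 20.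
- Merits: catalytic in chirality, two ring bonds in one step, ring A arrives fully methylated so no air-sensitive catechol is handled, and about six to seven steps overall.
- Weak points: in A8 the new stereocenter bears an aryl group and sits α to a masked aldehyde. Ring–chain tautomerism exposes that aldehyde, which can re-form the enamine with the same catalyst, so the configuration is at risk in the flask in which it is made. The later deoxygenation passes through an oxocarbenium ion at C2 that can lose the C3 proton, a second exit for the stereocenter. A5 is a hindered ortho-substituted arylacetaldehyde and prone to self-condensation.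
- Comparison: this road is shorter and needs no auxiliary. The chosen plan sets against it that its stereocenter flanks a carbonyl only in imide 13 and is moved out of that position by the next step.

Alternative 3: The cut is O1–C8a, as in the chosen plan, together with C4–C4a.
- Forward step: the alkoxide of (2S)-3-bromo-2-[3,4-dimethoxy-2-(methoxymethoxy)phenyl]propan-1-ol A9 would add to 4,5-dimethoxybenzyne A11, generated from 4,5-dimethoxy-2-(trimethylsilyl)phenyl trifluoromethanesulfonate A10 and CsF. The aryl anion would then displace bromide (6-exo-tet) to give chroman A12, which is the same compound as 19.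
- Merits: ring A enters with both methoxy groups, the aryne is symmetrical, and the catechol handling and the methylation step disappear.
- Weak points: A9 is a 1,3-bromohydrin. Its alkoxide can close to the oxetane 3-[3,4-dimethoxy-2-(methoxymethoxy)phenyl]oxetane A13, which is achiral, so reopening by bromide would return racemic A9. It can also eliminate HBr across the benzylic C–H. The aryl anion formed after O-addition is protonated by any alcohol present faster than it displaces a β-branched primary bromide. Enantiopure A9 needs a separate desymmetrisation.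
- Comparison: if it worked it would be two to three steps shorter after the stereocenter. The chosen plan sets against it a nucleophile with no internal leaving group to consume it and an electrophile, the ortho-quinone, that forms cleanly and reacts where its electronics dictate.

Key step: step 9

Remark: by the CIP rules the stereocenter of the target is (3S). Chroman numbering (O1, C2, C3, C4, C4a, C5–C8, C8a; primed locants for ring B) is used for the open-chain precursors as well.

## Route

Step 1
Reactants: 1 2,3-dimethoxyphenol
Product: 2 1,2-dimethoxy-3-(methoxymethoxy)benzene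
Conditions: MOMCl, i-Pr2NEt, CH2Cl2, 0 °C to rt
Reagents that add atoms: chloromethyl methyl ether, COCCl
Why: O-alkylation of the phenol with an α-chloro ether under amine base (acetal protection). The MOM ether is stable to base, organolithium, hydride, hydrogenolysis and periodate and later directs the metalation.

Step 2
Reactants: 2 1,2-dimethoxy-3-(methoxymethoxy)benzene
Product: 4 2-[3,4-dimethoxy-2-(methoxymethoxy)phenyl]ethan-1-ol, via aryllithium 3 (not isolated)
Conditions: n-BuLi, THF, 0 °C; then ethylene oxide, −78 °C to rt; aq. NH4Cl
Reagents that add atoms: ethylene oxide, C1CO1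
Why: Directed ortho-metalation: the chelating OMOM group is a stronger director than methoxy, so deprotonation should occur next to the acetal and not next to the distal methoxy group. The aryllithium then opens the epoxide (SN2) to install the two-carbon arm.

Step 3
Reactants: 4 2-[3,4-dimethoxy-2-(methoxymethoxy)phenyl]ethan-1-ol
Product: 6 [3,4-dimethoxy-2-(methoxymethoxy)phenyl]acetic acid, via arylacetaldehyde 5 (not isolated)
Conditions: TEMPO (cat.), NaClO2, NaOCl (cat.), MeCN/phosphate buffer (pH 6.7), 35 °C
Reagents that add atoms: sodium chlorite, [Na+].[O-]Cl=O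
Why: Nitroxyl-catalysed oxidation to the aldehyde followed in the same flask by Pinnick-type chlorite oxidation, a protocol established for electron-rich 2-arylethanols. The buffered medium spares the MOM acetal and the catalytic amount of hypochlorite limits ring chlorination.

Step 4
Reactants: 6 [3,4-dimethoxy-2-(methoxymethoxy)phenyl]acetic acid, 7 (4S)-4-benzyl-1,3-oxazolidin-2-one
Product: 9 (4S)-4-benzyl-3-{[3,4-dimethoxy-2-(methoxymethoxy)phenyl]acetyl}-1,3-oxazolidin-2-one, via mixed pivalic anhydride 8 (not isolated)
Conditions: t-BuCOCl, Et3N, THF, −20 °C; then LiCl, 7, −20 °C to rt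
Reagents that add atoms: none
Why: N-acylation of the oxazolidinone through the mixed pivalic anhydride with LiCl/Et3N activation, routine for arylacetic acids. The bulk of the pivaloyl group directs attack to the arylacetyl carbonyl.

Step 5
Reactants: 10 [3,4-bis(benzyloxy)phenyl]methanol
Product: 11 1,2-bis(benzyloxy)-4-(bromomethyl)benzene
Conditions: PBr3, Et2O, 0 °C
Reagents that add atoms: phosphorus tribromide, BrP(Br)Br
Why: Conversion of a benzylic alcohol into the bromide through its phosphite ester (SN2). The electron-rich bromide is used at once, without storage.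

Step 6
Reactants: 9 (4S)-4-benzyl-3-{[3,4-dimethoxy-2-(methoxymethoxy)phenyl]acetyl}-1,3-oxazolidin-2-one, 11 1,2-bis(benzyloxy)-4-(bromomethyl)benzene
Product: 13 (4S)-4-benzyl-3-{(2S)-3-[3,4-bis(benzyloxy)phenyl]-2-[3,4-dimethoxy-2-(methoxymethoxy)phenyl]propanoyl}-1,3-oxazolidin-2-one, via sodium enolate 12 (not isolated)
Conditions: NaN(SiMe3)2, THF, −78 °C; then 11, −78 to −40 °C; AcOH quench
Reagents that add atoms: none
Why: Evans asymmetric alkylation: the chelated (Z)-sodium enolate is shielded on one face by the C4 benzyl group of the (S)-auxiliary, so the bromide enters from the opposite face and should set the future C3 as (S). The low temperature and the cold acidic quench guard the acidic α-aryl position against epimerisation.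

Step 7
Reactants: 13 (4S)-4-benzyl-3-{(2S)-3-[3,4-bis(benzyloxy)phenyl]-2-[3,4-dimethoxy-2-(methoxymethoxy)phenyl]propanoyl}-1,3-oxazolidin-2-one
Product: 14 (2S)-3-[3,4-bis(benzyloxy)phenyl]-2-[3,4-dimethoxy-2-(methoxymethoxy)phenyl]propan-1-ol
Conditions: LiBH4, MeOH (1 equiv), THF, 0 °C
Reagents that add atoms: none
Why: Reductive cleavage of the N-acyl oxazolidinone with LiBH4 gives the primary alcohol and releases the auxiliary for recovery. From here on the stereocenter is no longer α to a carbonyl and should be configurationally stable.

Step 8
Reactants: 14 (2S)-3-[3,4-bis(benzyloxy)phenyl]-2-[3,4-dimethoxy-2-(methoxymethoxy)phenyl]propan-1-ol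
Product: 15 4-{(2S)-3-hydroxy-2-[3,4-dimethoxy-2-(methoxymethoxy)phenyl]propyl}benzene-1,2-diol
Conditions: H2 (1 atm), 10% Pd/C, EtOAc/MeOH, rt
Reagents that add atoms: none
Why: Hydrogenolysis of the two benzyl aryl ethers. The MOM acetal, the methyl ethers and the oxygen-free benzylic stereocenter are inert under neutral conditions, and the catechol is used directly under argon.

Step 9
Reactants: 15 4-{(2S)-3-hydroxy-2-[3,4-dimethoxy-2-(methoxymethoxy)phenyl]propyl}benzene-1,2-diol
Product: 18 (3S)-3-[3,4-dimethoxy-2-(methoxymethoxy)phenyl]-3,4-dihydro-2H-chromene-6,7-diol, via side-chain ortho-quinone 16 (not isolated), via chroman-6,7-dione 17 (not isolated)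
Conditions: NaIO4 (2.1 equiv), MeCN/aq. phosphate buffer (pH 6.5), 0 °C, Ar; then aq. Na2S2O4, EtOAc
Reagents that add atoms: none
Why: Periodate oxidises the catechol in a two-electron step to the 4-alkyl-ortho-quinone 16, in which C8a is the β-carbon of the C7 enone; the primary hydroxyl (future O1) adds there in a 6-exo-trig conjugate addition and enolisation re-aromatises ring A, closing ring C. The closest known reactions are the cyclisation of dopaquinone, the oxidative lactonisation of dihydrocaffeic acid to 6,7-dihydroxydihydrocoumarin and the addition of methanol to 4-methyl-ortho-benzoquinone generated with iodate, all of which place the heteroatom on this same carbon. The trioxygenated product catechol is a stronger reductant than 15 and is oxidised by 16 or by periodate as it forms, so two equivalents of oxidant are used to carry all material to the vinylogous-ester quinone 17, which dithionite returns to catechol 18 in the work-up. No stereocenter is created; C3 is a spectator and should be preserved as long as the quinones do not tautomerise to quinone methides through the C4 hydrogens, which is why the medium is cold and near neutral and the reduction is prompt. Regioselectivity between C8a and C5 (both ortho to the chain, both giving six-membered rings) rests on the preference of oxygen nucleophiles for 1,4-addition at the carbon para to the C6 oxygen, whereas C5 is reached only by 1,6-addition and is flanked by the C6 carbonyl. Chemoselectivity is secured by the substrate: the catechol is the only ring with free hydroxyls, the MOM ether keeps ring B from being oxidised or from acting as an oxygen nucleophile, and the neutral medium keeps the electron-rich ring B from adding through carbon.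

Step 10
Reactants: 18 (3S)-3-[3,4-dimethoxy-2-(methoxymethoxy)phenyl]-3,4-dihydro-2H-chromene-6,7-diol
Product: 19 (3S)-3-[3,4-dimethoxy-2-(methoxymethoxy)phenyl]-6,7-dimethoxy-3,4-dihydro-2H-chromene
Conditions: MeI, K2CO3, DMF (degassed), rt, Ar
Reagents that add atoms: iodomethane, CI
Why: Double Williamson O-methylation of the catechol under carbonate base. Exclusion of oxygen prevents re-oxidation of the electron-rich catechol, and C3 carries no acidic hydrogen under these conditions.

Step 11
Reactants: 19 (3S)-3-[3,4-dimethoxy-2-(methoxymethoxy)phenyl]-6,7-dimethoxy-3,4-dihydro-2H-chromene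
Product: 20 6-[(3S)-6,7-dimethoxy-3,4-dihydro-2H-chromen-3-yl]-2,3-dimethoxyphenol
Conditions: 3 M HCl, MeOH, 50 °C
Reagents that add atoms: none
Why: Acid-catalysed acetal exchange removes the MOM group as dimethoxymethane. Aryl methyl ethers and the chroman ether are stable to dilute acid.

Step 12
Reactants: 20 6-[(3S)-6,7-dimethoxy-3,4-dihydro-2H-chromen-3-yl]-2,3-dimethoxyphenol
Product: 21 5-[(3S)-6,7-dimethoxy-3,4-dihydro-2H-chromen-3-yl]-2,3-dimethoxycyclohexa-2,5-diene-1,4-dione
Conditions: (KSO3)2NO, KH2PO4, H2O/acetone, rt
Reagents that add atoms: potassium nitrosodisulfonate, [K+].[K+].[O]N(S(=O)(=O)[O-])S(=O)(=O)[O-]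
Why: Teuber oxidation: the nitroxyl radical converts the phenol to a phenoxyl radical, a second equivalent combines at the free para position C5', and loss of imidodisulfonate gives the para-quinone. Aryl ethers of ring A are not attacked by this oxidant and the buffered medium should protect the C3 stereocenter.

## Compound list

1 | 2,3-dimethoxyphenol | COc1cccc(O)c1OC | starting material
2 | 1,2-dimethoxy-3-(methoxymethoxy)benzene | COCOc1cccc(OC)c1OC | intermediate
3 | [3,4-dimethoxy-2-(methoxymethoxy)phenyl]lithium | [Li]c1ccc(OC)c(OC)c1OCOC | intermediate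
4 | 2-[3,4-dimethoxy-2-(methoxymethoxy)phenyl]ethan-1-ol | OCCc1ccc(OC)c(OC)c1OCOC | intermediate
5 | [3,4-dimethoxy-2-(methoxymethoxy)phenyl]acetaldehyde | O=CCc1ccc(OC)c(OC)c1OCOC | intermediate
6 | [3,4-dimethoxy-2-(methoxymethoxy)phenyl]acetic acid | OC(=O)Cc1ccc(OC)c(OC)c1OCOC | intermediate
7 | (4S)-4-benzyl-1,3-oxazolidin-2-one | O=C1N[C@@H](Cc2ccccc2)CO1 | starting material
8 | [3,4-dimethoxy-2-(methoxymethoxy)phenyl]acetic 2,2-dimethylpropanoic anhydride | CC(C)(C)C(=O)OC(=O)Cc1ccc(OC)c(OC)c1OCOC | intermediate
9 | (4S)-4-benzyl-3-{[3,4-dimethoxy-2-(methoxymethoxy)phenyl]acetyl}-1,3-oxazolidin-2-one | O=C(Cc1ccc(OC)c(OC)c1OCOC)N1[C@@H](Cc2ccccc2)COC1=O | intermediate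
10 | [3,4-bis(benzyloxy)phenyl]methanol | OCc1ccc(OCc2ccccc2)c(OCc2ccccc2)c1 | starting material
11 | 1,2-bis(benzyloxy)-4-(bromomethyl)benzene | BrCc1ccc(OCc2ccccc2)c(OCc2ccccc2)c1 | intermediate
12 | sodium (Z)-1-[(4S)-4-benzyl-2-oxo-1,3-oxazolidin-3-yl]-2-[3,4-dimethoxy-2-(methoxymethoxy)phenyl]ethen-1-olate | [Na+].[O-]/C(=C\c1ccc(OC)c(OC)c1OCOC)N1[C@@H](Cc2ccccc2)COC1=O | intermediate
13 | (4S)-4-benzyl-3-{(2S)-3-[3,4-bis(benzyloxy)phenyl]-2-[3,4-dimethoxy-2-(methoxymethoxy)phenyl]propanoyl}-1,3-oxazolidin-2-one | O=C([C@@H](Cc1ccc(OCc2ccccc2)c(OCc2ccccc2)c1)c1ccc(OC)c(OC)c1OCOC)N1[C@@H](Cc2ccccc2)COC1=O | intermediate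
14 | (2S)-3-[3,4-bis(benzyloxy)phenyl]-2-[3,4-dimethoxy-2-(methoxymethoxy)phenyl]propan-1-ol | OC[C@@H](Cc1ccc(OCc2ccccc2)c(OCc2ccccc2)c1)c1ccc(OC)c(OC)c1OCOC | intermediate
15 | 4-{(2S)-3-hydroxy-2-[3,4-dimethoxy-2-(methoxymethoxy)phenyl]propyl}benzene-1,2-diol | OC[C@@H](Cc1ccc(O)c(O)c1)c1ccc(OC)c(OC)c1OCOC | intermediate
16 | 4-{(2S)-3-hydroxy-2-[3,4-dimethoxy-2-(methoxymethoxy)phenyl]propyl}cyclohexa-3,5-diene-1,2-dione | OC[C@@H](CC1=CC(=O)C(=O)C=C1)c1ccc(OC)c(OC)c1OCOC | intermediate
17 | (3S)-3-[3,4-dimethoxy-2-(methoxymethoxy)phenyl]-3,4-dihydro-2H-chromene-6,7-dione | COCOc1c([C@H]2COC3=CC(=O)C(=O)C=C3C2)ccc(OC)c1OC | intermediate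
18 | (3S)-3-[3,4-dimethoxy-2-(methoxymethoxy)phenyl]-3,4-dihydro-2H-chromene-6,7-diol | COCOc1c([C@H]2COc3cc(O)c(O)cc3C2)ccc(OC)c1OC | intermediate
19 | (3S)-3-[3,4-dimethoxy-2-(methoxymethoxy)phenyl]-6,7-dimethoxy-3,4-dihydro-2H-chromene | COCOc1c([C@H]2COc3cc(OC)c(OC)cc3C2)ccc(OC)c1OC | intermediate
20 | 6-[(3S)-6,7-dimethoxy-3,4-dihydro-2H-chromen-3-yl]-2,3-dimethoxyphenol | COc1ccc([C@H]2COc3cc(OC)c(OC)cc3C2)c(O)c1OC | intermediate
21 | 5-[(3S)-6,7-dimethoxy-3,4-dihydro-2H-chromen-3-yl]-2,3-dimethoxycyclohexa-2,5-diene-1,4-dione | COC1=C(OC)C(=O)C([C@H]2COc3cc(OC)c(OC)cc3C2)=CC1=O | target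

## Step count and least certain steps

Total: 12 steps. Longest linear sequence: 11 steps (1 to 21 through steps 1–4 and 6–12); step 5 is a one-step branch.

Step 9 (key step). The most likely failure is that the neutral primary hydroxyl adds too slowly to quinone 16. Tautomerisation through the C4 hydrogens to a quinone methide would then compete (erosion of C3 or oligomers), as would hydration or intermolecular coupling of the quinone. The fallback forms the same O1–C8a bond by copper-catalysed O-arylation instead of oxidation. It sets out from imide 9. Enolate 12 is alkylated under the conditions of step 6 with commercial 1-bromo-2-(bromomethyl)-4,5-dimethoxybenzene (COc1cc(CBr)c(Br)cc1OC) to give (4S)-4-benzyl-3-{(2S)-3-(2-bromo-4,5-dimethoxyphenyl)-2-[3,4-dimethoxy-2-(methoxymethoxy)phenyl]propanoyl}-1,3-oxazolidin-2-one F1. LiBH4 reduction as in step 7 should give (2S)-3-(2-bromo-4,5-dimethoxyphenyl)-2-[3,4-dimethoxy-2-(methoxymethoxy)phenyl]propan-1-ol F2. An Ullmann-type intramolecular C–O coupling (CuI, 1,10-phenanthroline, Cs2CO3, toluene, 110 °C) would close ring C and rejoin the route at 19. This fallback is shorter than the main sequence; it is held in reserve because the plan is built on the oxidative closure.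

Step 6. The ortho-substituted, aryl-stabilised enolate 12 may alkylate sluggishly and decompose on warming, and proton exchange between product 13 and unreacted enolate would erode the diastereomeric purity. The fallback replaces auxiliary control by catalytic asymmetric hydrogenation and sets out from acid 6. Perkin condensation with commercial 3,4-bis(benzyloxy)benzaldehyde (O=Cc1ccc(OCc2ccccc2)c(OCc2ccccc2)c1; Ac2O, Et3N, 110 °C) should give (2E)-3-[3,4-bis(benzyloxy)phenyl]-2-[3,4-dimethoxy-2-(methoxymethoxy)phenyl]prop-2-enoic acid F3. Hydrogenation with H2 and [Ir(cod)(L*)][B(3,5-(CF3)2C6H3)4] (L* = chiral spiro phosphine–oxazoline, enantiomer chosen to deliver the S acid; Et3N, MeOH) should give (2S)-3-[3,4-bis(benzyloxy)phenyl]-2-[3,4-dimethoxy-2-(methoxymethoxy)phenyl]propanoic acid F4, the benzyl ethers being inert to the homogeneous catalyst. Reduction with LiAlH4 in THF at 0 °C returns to the route at 14.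

Step 2. Deprotonation may leak to the position next to the distal methoxy group, and the chelated aryllithium 3 may open ethylene oxide slowly, allowing epoxide oligomerisation. The fallback fixes the substitution pattern through the phenol and sets out from 1. Magnesium-mediated ortho-formylation (MgCl2, Et3N, paraformaldehyde, MeCN, reflux) can only occupy the single free ortho position and should give 2-hydroxy-3,4-dimethoxybenzaldehyde F5. Protection as in step 1 gives 3,4-dimethoxy-2-(methoxymethoxy)benzaldehyde F6. Wittig methylenation (Ph3PCH3Br, KOt-Bu, THF) gives 1-ethenyl-3,4-dimethoxy-2-(methoxymethoxy)benzene F7. Hydroboration with 9-BBN gives 9-{2-[3,4-dimethoxy-2-(methoxymethoxy)phenyl]ethyl}-9-borabicyclo[3.3.1]nonane F8, not isolated, and NaOH/H2O2 oxidation returns to the route at 4.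

Step 12. The nitroxyl may combine at the methoxy-bearing ortho carbon instead of C5' (loss of methanol to an ortho-quinone), or conversion may stall and the product quinone degrade during a long exposure to the aqueous medium. The fallback introduces the C5' heteroatom by electrophilic substitution that only a phenoxide undergoes, and sets out from 20. Azo coupling with commercial 4-methoxybenzenediazonium tetrafluoroborate (COc1ccc([N+]#N)cc1.F[B-](F)(F)F; aq. NaOH, 0 °C) should give 6-[(3S)-6,7-dimethoxy-3,4-dihydro-2H-chromen-3-yl]-2,3-dimethoxy-4-[(E)-(4-methoxyphenyl)diazenyl]phenol F9. Reduction with Na2S2O4 gives 4-amino-6-[(3S)-6,7-dimethoxy-3,4-dihydro-2H-chromen-3-yl]-2,3-dimethoxyphenol F10. Oxidation with FeCl3 in cold dilute HCl passes through 6-[(3S)-6,7-dimethoxy-3,4-dihydro-2H-chromen-3-yl]-4-imino-2,3-dimethoxycyclohexa-2,5-dien-1-one F11, not isolated, whose hydrolysis in the flask returns to the route at 21.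

## Further compounds

F1 | step 9 | (4S)-4-benzyl-3-{(2S)-3-(2-bromo-4,5-dimethoxyphenyl)-2-[3,4-dimethoxy-2-(methoxymethoxy)phenyl]propanoyl}-1,3-oxazolidin-2-one | O=C([C@@H](Cc1cc(OC)c(OC)cc1Br)c1ccc(OC)c(OC)c1OCOC)N1[C@@H](Cc2ccccc2)COC1=O
F2 | step 9 | (2S)-3-(2-bromo-4,5-dimethoxyphenyl)-2-[3,4-dimethoxy-2-(methoxymethoxy)phenyl]propan-1-ol | OC[C@@H](Cc1cc(OC)c(OC)cc1Br)c1ccc(OC)c(OC)c1OCOC
F3 | step 6 | (2E)-3-[3,4-bis(benzyloxy)phenyl]-2-[3,4-dimethoxy-2-(methoxymethoxy)phenyl]prop-2-enoic acid | OC(=O)/C(=C/c1ccc(OCc2ccccc2)c(OCc2ccccc2)c1)c1ccc(OC)c(OC)c1OCOC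
F4 | step 6 | (2S)-3-[3,4-bis(benzyloxy)phenyl]-2-[3,4-dimethoxy-2-(methoxymethoxy)phenyl]propanoic acid | OC(=O)[C@@H](Cc1ccc(OCc2ccccc2)c(OCc2ccccc2)c1)c1ccc(OC)c(OC)c1OCOC
F5 | step 2 | 2-hydroxy-3,4-dimethoxybenzaldehyde | COc1ccc(C=O)c(O)c1OC
F6 | step 2 | 3,4-dimethoxy-2-(methoxymethoxy)benzaldehyde | COCOc1c(C=O)ccc(OC)c1OC
F7 | step 2 | 1-ethenyl-3,4-dimethoxy-2-(methoxymethoxy)benzene | C=Cc1ccc(OC)c(OC)c1OCOC
F8 | step 2 | 9-{2-[3,4-dimethoxy-2-(methoxymethoxy)phenyl]ethyl}-9-borabicyclo[3.3.1]nonane | COCOc1c(CCB2C3CCCC2CCC3)ccc(OC)c1OC
F9 | step 12 | 6-[(3S)-6,7-dimethoxy-3,4-dihydro-2H-chromen-3-yl]-2,3-dimethoxy-4-[(E)-(4-methoxyphenyl)diazenyl]phenol | COc1ccc(/N=N/c2cc([C@H]3COc4cc(OC)c(OC)cc4C3)c(O)c(OC)c2OC)cc1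
F10 | step 12 | 4-amino-6-[(3S)-6,7-dimethoxy-3,4-dihydro-2H-chromen-3-yl]-2,3-dimethoxyphenol | Nc1cc([C@H]2COc3cc(OC)c(OC)cc3C2)c(O)c(OC)c1OC
F11 | step 12 | 6-[(3S)-6,7-dimethoxy-3,4-dihydro-2H-chromen-3-yl]-4-imino-2,3-dimethoxycyclohexa-2,5-dien-1-one | COC1=C(OC)C(=N)C=C([C@H]2COc3cc(OC)c(OC)cc3C2)C1=O
A1 | alternative 1 | 6,7-dimethoxy-2H-chromene | COc1cc2OCC=Cc2cc1OC
A2 | alternative 1 | 2,3-dimethoxycyclohexa-2,5-diene-1,4-dione (2,3-dimethoxy-1,4-benzoquinone) | COC1=C(OC)C(=O)C=CC1=O
A3 | alternative 1 | cis-8-hydroxy-2,3,9,10-tetramethoxypterocarpan, C6a configured as the future C3 of the target | COc1cc2OC[C@H]3[C@@H](c2cc1OC)Oc1c(OC)c(OC)c(O)cc13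
A4 | alternative 1 | 2-[(3S)-6,7-dimethoxy-3,4-dihydro-2H-chromen-3-yl]-5,6-dimethoxybenzene-1,4-diol | COc1c(OC)c(O)c([C@H]2COc3cc(OC)c(OC)cc3C2)cc1O
A5 | alternative 2 | [2-(benzyloxy)-3,4-dimethoxyphenyl]acetaldehyde | O=CCc1ccc(OC)c(OC)c1OCc1ccccc1
A6 | alternative 2 | 4,5-dimethoxy-2-[(4-methylbenzenesulfonyl)methyl]phenol | COc1cc(O)c(CS(=O)(=O)c2ccc(C)cc2)cc1OC
A7 | alternative 2 | 4,5-dimethoxy-6-methylidenecyclohexa-2,4-dien-1-one | C=C1C=C(OC)C(OC)=CC1=O
A8 | alternative 2 | (3S)-3-[2-(benzyloxy)-3,4-dimethoxyphenyl]-6,7-dimethoxy-3,4-dihydro-2H-chromen-2-ol, anomeric mixture at C2 | COc1ccc([C@H]2C(O)Oc3cc(OC)c(OC)cc3C2)c(OCc2ccccc2)c1OC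
A9 | alternative 3 | (2S)-3-bromo-2-[3,4-dimethoxy-2-(methoxymethoxy)phenyl]propan-1-ol | OC[C@@H](CBr)c1ccc(OC)c(OC)c1OCOC
A10 | alternative 3 | 4,5-dimethoxy-2-(trimethylsilyl)phenyl trifluoromethanesulfonate | COc1cc(OS(=O)(=O)C(F)(F)F)c([Si](C)(C)C)cc1OC
A11 | alternative 3 | 4,5-dimethoxybenzyne (1,2-didehydro-4,5-dimethoxybenzene) | COC1=CC#CC=C1OC
A12 | alternative 3 | (3S)-3-[3,4-dimethoxy-2-(methoxymethoxy)phenyl]-6,7-dimethoxy-3,4-dihydro-2H-chromene (identical with 19) | COCOc1c([C@H]2COc3cc(OC)c(OC)cc3C2)ccc(OC)c1OC
A13 | alternative 3 | 3-[3,4-dimethoxy-2-(methoxymethoxy)phenyl]oxetane | COCOc1c(C2COC2)ccc(OC)c1OC
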